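The 2,5-dihydrofuran ring (acetal carbon C14, ring oxygen, C11 bearing the diol side chain, and C9=C10) is the cycloisomer of an α-hydroxyallene. It is therefore opened across the O–C11 bond to a six-membered lactol (hydroxyl on C14) carrying an exocyclic allene C9=C10=C11. A single gold-catalysed 5-endo closure forms this last ring, converts the allene axis into the C11 stereocentre and fixes the C14 acetal configuration through the trans-fused pyran chair. The allenyl lactol comes from an alkynyl epoxide by palladium-catalysed carbonylative lactonisation; the nine-membered ring is closed by metathesis on a trans-disubstituted butyrolactone assembled from furan-2(5H)-one and (S)-linalool.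

Key step: step 19

Locants used for all compounds (those of the target): C1 ring carbon bearing the exocyclic CH2; C2; C3 and C4 oxirane carbons; C5 C(CH3)OH; C6; C7; C8 ring-fusion CH bonded to C9; C9=C10 dihydrofuran alkene; C11 OCH of the dihydrofuran; C12 CH(OH); C13 C(CH3)2OH; C14 acetal CH; C15 OCH2; C16 ring-fusion CH bearing C15 and C1.

Remark: (S)-(+)-linalool of high enantiomeric purity is taken as commercially available; the named enantiomers of BINAP and of 2,5-diphenylpyrrolidine are meant as those that deliver the stated configurations; allene axes are written in SMILES with @ on the central allene carbon.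

Step 1
Reactants: 1 2,3-dibromopropene
Product: 2 2-bromopenta-1,4-diene
Conditions: CH2=CHMgBr (1.1 equiv), CuI (5 mol %), THF, −20 to 0 °C
Reagents that add atoms: vinylmagnesium bromide, C=C[Mg]Br
Why: Copper-catalysed allylic substitution (Kumada-type coupling) by the vinyl Grignard reagent takes place at the allylic C–Br bond only, and attack at either allyl terminus gives the same 1,4-diene.

Step 2
Reactants: 2 2-bromopenta-1,4-diene
Product: 4 4,4,5,5-tetramethyl-2-(penta-1,4-dien-2-yl)-1,3,2-dioxaborolane, via Grignard reagent 3 (not isolated)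
Conditions: Mg turnings, THF, 40 °C; then i-PrOB(pin), −78 °C to rt
Reagents that add atoms: 2-isopropoxy-4,4,5,5-tetramethyl-1,3,2-dioxaborolane, CC(C)OB1OC(C)(C)C(C)(C)O1
Why: Magnesium insertion into the alkenyl bromide followed by borylation of the Grignard reagent with the isopropoxy boronic ester is a standard route to alkenyl pinacol boronates.

Step 3
Reactants: 4 alkenyl pinacol boronate; 5 furan-2(5H)-one
Product: 6 (4R)-4-(penta-1,4-dien-2-yl)oxolan-2-one
Conditions: [Rh(OH)(cod)]2 (2.5 mol %), (R)-BINAP (6 mol %), KOH (0.2 equiv), 1,4-dioxane/H2O 10:1, 50 °C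
Reagents that add atoms: none
Why: Hayashi–Miyaura rhodium-catalysed asymmetric conjugate addition, in which the alkenyl group is expected to be delivered from the (R)-BINAP–rhodium complex to one face of the butenolide and so sets C16 as R.

Step 4
Reactants: 7 (S)-linalool
Product: 8 (5S)-5-ethenyl-5-methyloxolan-2-ol (both anomers)
Conditions: O3 (Sudan red 7B end point), CH2Cl2/MeOH 5:1, −78 °C; then Me2S, −78 °C to rt
Reagents that add atoms: ozone, [O-][O+]=O
Why: Chemoselective ozonolysis, in which ozone attacks the electron-rich trisubstituted alkene far faster than the vinyl group and the γ-hydroxy aldehyde closes to the lactol with the carbinol stereocentre (later C5) untouched.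

Step 5
Reactants: 8 lactol
Product: 10 (3S)-5-iodo-3-methylpent-1-en-3-ol, via iodo formate 9 (not isolated)
Conditions: PhI(OAc)2 (1.3 equiv), I2 (1.0 equiv), CH2Cl2, visible light, rt; aq Na2S2O3 wash; then KHCO3 (0.2 equiv), MeOH, 0 °C
Reagents that add atoms: iodine, II
Why: Suárez hypoiodite fragmentation, in which the anomeric alkoxy radical undergoes β-scission of the ring C–C bond to a formate and a primary radical that iodine traps, so the chain is shortened by exactly one carbon, and mild methanolysis then frees the tertiary alcohol without change at the stereocentre.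

Step 6
Reactants: 10 iodo alcohol
Product: 11 [(3S)-5-iodo-3-methylpent-1-en-3-yl]oxy(trimethyl)silane
Conditions: 1-(trimethylsilyl)imidazole (1.5 equiv), CH2Cl2, rt
Reagents that add atoms: 1-(trimethylsilyl)imidazole, C[Si](C)(C)n1ccnc1
Why: Neutral silylation of the tertiary alcohol protects it for the enolate alkylation and avoids the base that would cyclise the iodo alcohol to a tetrahydrofuran.

Step 7
Reactants: 6 (4R)-lactone; 11 silyl ether iodide
Product: 12 (3S,4R)-3-[(3S)-3-methyl-3-(trimethylsilyloxy)pent-4-en-1-yl]-4-(penta-1,4-dien-2-yl)oxolan-2-one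
Conditions: LiN(i-Pr)2 (1.1 equiv), THF, −78 °C; then 11 (1.3 equiv), HMPA (3 equiv), −78 to −30 °C
Reagents that add atoms: none
Why: Alkylation of the lactone lithium enolate by the primary iodide should occur anti to the C16 alkenyl group and so sets C8 trans to C16.

Step 8
Reactants: 12 triene lactone
Product: 14 (3aR,6Z,8S,10aS)-8-hydroxy-8-methyl-4-methylidene-3,3a,4,5,8,9,10,10a-octahydro-1H-cyclonona[c]furan-1-one, via silyl ether 13 (not isolated)
Conditions: second-generation Hoveyda–Grubbs catalyst RuCl2(H2IMes)(=CH-C6H4-2-O-i-Pr) (10 mol %), 1,4-benzoquinone (20 mol %), toluene (1 mM), 80 °C; then citric acid (0.2 equiv), MeOH, rt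
Reagents that add atoms: none
Why: Ring-closing metathesis, in which the alkylidene forms at the unhindered allyl terminus whose only ring-closing partner is the carbinol vinyl group, while the tertiary silyl ether slows loading of ruthenium on that vinyl group and with it the competing seven-membered closure onto the 1,1-disubstituted alkene; the nine-membered ring can only hold the Z alkene, and acidic methanol then removes the silyl group.

Step 9
Reactants: 14 hydroxy lactone
Product: 15 epoxy lactone (3R,4R,5S,8S,16R)
Conditions: VO(acac)2 (5 mol %), t-BuOOH (1.5 equiv), CH2Cl2, 0 °C to rt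
Reagents that add atoms: tert-butyl hydroperoxide, CC(C)(C)OO
Why: Vanadium-catalysed hydroxyl-directed epoxidation, in which the vanadate ester of the tertiary allylic alcohol delivers oxygen to the neighbouring Z alkene on the hydroxyl-bearing face (cis-selective also in medium rings), which sets C3 and C4 and leaves the remote 1,1-disubstituted alkene alone.

Step 10
Reactants: 15 epoxy lactone
Product: 16 lactol of 15 (C9 hemiacetal; both anomers)
Conditions: i-Bu2AlH (2.2 equiv), CH2Cl2, −78 °C; aq potassium sodium tartrate
Reagents that add atoms: none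
Why: Partial reduction of the γ-lactone with i-Bu2AlH at low temperature stops at the aluminium lactolate, and the epoxy alcohol is inert under these conditions.

Step 11
Reactants: 16 lactol
Product: 17 (1R,2S,5S,6R,9R)-5-ethynyl-6-(hydroxymethyl)-2-methyl-7-methylidene-10-oxabicyclo[7.1.0]decan-2-ol
Conditions: dimethyl (1-diazo-2-oxopropyl)phosphonate (1.5 equiv), K2CO3 (2 equiv), MeOH, 0 °C to rt
Reagents that add atoms: dimethyl (1-diazo-2-oxopropyl)phosphonate, COP(=O)(OC)C(=[N+]=[N-])C(C)=O
Why: Ohira–Bestmann (Seyferth–Gilbert) homologation of the lactol through its open hydroxy aldehyde gives the terminal alkyne C9≡C10 and frees the C15 hydroxyl, the mild base at 0 °C not being expected to epimerise C8.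

Step 12
Reactants: 17 alkyne diol
Product: 18 bis(trimethylsilyl) ether of 17 (O5 and O15)
Conditions: 1-(trimethylsilyl)imidazole (3 equiv), CH2Cl2, rt
Reagents that add atoms: 1-(trimethylsilyl)imidazole, C[Si](C)(C)n1ccnc1
Why: Silylation of both hydroxyl groups under neutral conditions masks the acidic protons before the acetylide is made.

Step 13
Reactants: 19 3-methylbutane-1,3-diol
Product: 20 3-methyl-1,3-bis(triethylsilyloxy)butane
Conditions: Et3SiOTf (2.3 equiv), 2,6-lutidine (3 equiv), CH2Cl2, 0 °C
Reagents that add atoms: triethylsilyl trifluoromethanesulfonate, CC[Si](CC)(CC)OS(=O)(=O)C(F)(F)F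
Why: Exhaustive silylation with the silyl triflate covers the primary and the hindered tertiary hydroxyl.

Step 14
Reactants: 20 bis-silyl ether
Product: 21 3-methyl-3-(triethylsilyloxy)butanal
Conditions: (COCl)2 (2 equiv), DMSO (4 equiv), CH2Cl2, −78 to −40 °C; then Et3N (6 equiv), −78 °C to rt
Reagents that add atoms: none
Why: Swern oxidation with oxidative desilylation, in which the chlorosulfonium salt cleaves the unhindered primary triethylsilyl ether selectively and oxidises it to the aldehyde while the tertiary silyl ether stays.

Step 15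
Reactants: 21 aldehyde
Product: 22 (2R)-2-chloro-3-methyl-3-(triethylsilyloxy)butanal
Conditions: N-chlorosuccinimide (1.2 equiv), (2S,5S)-2,5-diphenylpyrrolidine (10 mol %), CH2Cl2, 0 °C to rt; used crude
Reagents that add atoms: N-chlorosuccinimide, O=C1CCC(=O)N1Cl
Why: Enamine-catalysed α-chlorination of the aldehyde (Jørgensen type), in which the C2-symmetric pyrrolidine shields one enamine face and sets the chlorine-bearing carbon (later C12).

Step 16
Reactants: 18 bis-silyl alkyne; 22 (2R)-chloro aldehyde
Product: 24 trans-alkynyl epoxide diol (11S,12R), via chlorohydrin 23 (not isolated)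
Conditions: n-BuLi (1.05 equiv), THF, −78 °C; then 22 (1.3 equiv), −78 °C; then K2CO3 (0.5 equiv), MeOH, 0 °C to rt
Reagents that add atoms: none
Why: Lithium acetylide addition to the α-chloro aldehyde under Cornforth control should give the anti chlorohydrin (sets C11), whose alkoxide then displaces chloride with inversion at C12 to the trans alkynyl oxirane, while methanol removes both trimethylsilyl groups.

Step 17
Reactants: 24 alkynyl epoxide diol
Product: 25 allenyl δ-lactone (Sa,12R)
Conditions: Pd2(dba)3·CHCl3 (5 mol %), PPh3 (20 mol %), CO (10 bar), THF (5 mM), 40 °C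
Reagents that add atoms: carbon monoxide, [C-]#[O+]
Why: Tsuji-type carbonylation of a propargylic oxirane, in which zerovalent palladium opens the alkynyl epoxide by anti SN2′ attack at C9, CO inserts into the allenyl–palladium bond and the C15 hydroxyl captures the acylpalladium to close the six-membered lactone, so the C11 centre is transferred into the (Sa) allene axis and C12 keeps its oxygen as the free hydroxyl.

Step 18
Reactants: 25 allenyl lactone
Product: 26 allenyl lactol (C14 hemiacetal; both anomers)
Conditions: i-Bu2AlH (3.5 equiv), CH2Cl2, −78 °C; aq potassium sodium tartrate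
Reagents that add atoms: none
Why: Partial 1,2-reduction of the lactone by i-Bu2AlH at −78 °C stops at the aluminium lactolate and gives the six-membered lactol without touching the allene.

Step 19
Reactants: 26 allenyl lactol
Product: 27 13-O-triethylsilyl ether of the target (3R,4R,5S,8S,11R,12R,14S,16R)
Conditions: Ph3PAuNTf2 (5 mol %), THF, −20 °C to rt
Reagents that add atoms: none
Why: Cationic monovalent gold π-coordinates the C10=C11 bond of the allene on the face away from the lactol oxygen, O(C14) adds to C11 in a 5-endo-trig closure of the dihydrofuran, and protodeauration of the C10–Au bond frees the catalyst. The closest known reaction type is the gold- or silver-catalysed cycloisomerisation of α-hydroxyallenes to 2,5-dihydrofurans, which runs with axis-to-centre chirality transfer. C11 is controlled by the (Sa) allene axis alone: the oxygen has to approach in the plane of the C9 substituents from the C14 side, so the C12 branch ends on the face fixed by the axis and C11 becomes R (net inversion relative to the oxirane C11–O bond of 24). C14 is controlled by the trans-fused chair of the pyran ring: only the equatorial lactol oxygen lies in that plane, the anomers interconvert under the reaction conditions, and the acetal is expected with H-14 axial (14S). The step needs chemoselectivity for the lactol hydroxyl at C11 over the free C12 hydroxyl at C9 and over dehydrative aromatisation to a furan; the fully substituted, acetal-flanked C9 terminus should disfavour the first and the neutral, aprotic conditions the second.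

Step 20
Reactants: 27 silyl ether
Product: 28 target CNP0281409.2
Conditions: Bu4NF (2 equiv), THF, 0 to 40 °C
Reagents that add atoms: none
Why: Fluoride cleaves the tertiary triethylsilyl ether, and the acetal, the epoxy alcohol and the alkenes should be stable to these mildly basic conditions.

Compound list
1 | 2,3-dibromopropene | C=C(Br)CBr | starting material
2 | 2-bromopenta-1,4-diene | C=CCC(Br)=C | intermediate
3 | penta-1,4-dien-2-ylmagnesium bromide (not isolated) | C=CCC(=C)[Mg]Br | intermediate
4 | 4,4,5,5-tetramethyl-2-(penta-1,4-dien-2-yl)-1,3,2-dioxaborolane | C=CCC(=C)B1OC(C)(C)C(C)(C)O1 | intermediate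
5 | furan-2(5H)-one | O=C1C=CCO1 | starting material
6 | (4R)-4-(penta-1,4-dien-2-yl)oxolan-2-one | O=C1C[C@H](C(=C)CC=C)CO1 | intermediate
7 | (S)-linalool, (3S)-3,7-dimethylocta-1,6-dien-3-ol | C=C[C@@](C)(O)CCC=C(C)C | starting material
8 | (5S)-5-ethenyl-5-methyloxolan-2-ol (both anomers) | C=C[C@]1(C)CCC(O)O1 | intermediate
9 | (3S)-5-iodo-3-methylpent-1-en-3-yl formate (not isolated) | C=C[C@@](C)(OC=O)CCI | intermediate
10 | (3S)-5-iodo-3-methylpent-1-en-3-ol | C=C[C@@](C)(O)CCI | intermediate
11 | [(3S)-5-iodo-3-methylpent-1-en-3-yl]oxy(trimethyl)silane | C=C[C@@](C)(O[Si](C)(C)C)CCI | intermediate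
12 | (3S,4R)-3-[(3S)-3-methyl-3-(trimethylsilyloxy)pent-4-en-1-yl]-4-(penta-1,4-dien-2-yl)oxolan-2-one | O=C1OC[C@@H](C(=C)CC=C)[C@@H]1CC[C@](C)(O[Si](C)(C)C)C=C | intermediate
13 | O5-trimethylsilyl ether of 14 (not isolated) | C=C1C/C=C\[C@@](C)(O[Si](C)(C)C)CC[C@@H]2C(=O)OC[C@@H]12 | intermediate
14 | (3aR,6Z,8S,10aS)-8-hydroxy-8-methyl-4-methylidene-3,3a,4,5,8,9,10,10a-octahydro-1H-cyclonona[c]furan-1-one; in the locants used here (3Z,5S,8S,16R) with the lactone C9(=O)–O–C15 trans-fused at C8–C16 | C=C1C/C=C\[C@@](C)(O)CC[C@@H]2C(=O)OC[C@@H]12 | intermediate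
15 | cis C3–C4 epoxide of 14 with the oxirane oxygen syn to the C5 hydroxyl (3R,4R,5S,8S,16R) | C=C1C[C@H]2O[C@H]2[C@@](C)(O)CC[C@@H]2C(=O)OC[C@@H]12 | intermediate
16 | lactol of 15 (C9 hemiacetal; both anomers) | C=C1C[C@H]2O[C@H]2[C@@](C)(O)CC[C@@H]2C(O)OC[C@@H]12 | intermediate
17 | (1R,2S,5S,6R,9R)-5-ethynyl-6-(hydroxymethyl)-2-methyl-7-methylidene-10-oxabicyclo[7.1.0]decan-2-ol; ethynyl C9≡C10 on C8 and C15H2OH on C16 | C=C1C[C@H]2O[C@H]2[C@@](C)(O)CC[C@H](C#C)[C@H]1CO | intermediate
18 | bis(trimethylsilyl) ether of 17 (O5 and O15) | C=C1C[C@H]2O[C@H]2[C@@](C)(O[Si](C)(C)C)CC[C@H](C#C)[C@H]1CO[Si](C)(C)C | intermediate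
19 | 3-methylbutane-1,3-diol | CC(C)(O)CCO | starting material
20 | 3-methyl-1,3-bis(triethylsilyloxy)butane | CC[Si](CC)(CC)OCCC(C)(C)O[Si](CC)(CC)CC | intermediate
21 | 3-methyl-3-(triethylsilyloxy)butanal | O=CCC(C)(C)O[Si](CC)(CC)CC | intermediate
22 | (2R)-2-chloro-3-methyl-3-(triethylsilyloxy)butanal | O=C[C@H](Cl)C(C)(C)O[Si](CC)(CC)CC | intermediate
23 | (11S,12S)-chlorohydrin (not isolated): 18 with C10 bonded to C11H(OH)–C12H(Cl)–C13(CH3)2OSiEt3 | C=C1C[C@H]2O[C@H]2[C@@](C)(O[Si](C)(C)C)CC[C@H](C#C[C@H](O)[C@H](Cl)C(C)(C)O[Si](CC)(CC)CC)[C@H]1CO[Si](C)(C)C | intermediate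
24 | (11S,12R)-trans-alkynyl epoxide diol: 17 with C10 bonded to the oxirane C11–C12 that carries C13(CH3)2OSiEt3 | C=C1C[C@H]2O[C@H]2[C@@](C)(O)CC[C@H](C#C[C@@H]3O[C@H]3C(C)(C)O[Si](CC)(CC)CC)[C@H]1CO | intermediate
25 | (Sa,12R)-allenyl δ-lactone: ring O15–C14(=O)–C9–C8–C16–C15 with exocyclic allene C9=C10=C11H–C12H(OH)–C13(CH3)2OSiEt3; nine-membered ring as in 15 | O=C3OC[C@H]1C(=C)C[C@H]2O[C@H]2[C@@](C)(O)CC[C@@H]1C3=[C@]=C([H])[C@@H](O)C(C)(C)O[Si](CC)(CC)CC | intermediate
26 | lactol of 25 (C14 hemiacetal; both anomers; Sa allene) | OC3OC[C@H]1C(=C)C[C@H]2O[C@H]2[C@@](C)(O)CC[C@@H]1C3=[C@]=C([H])[C@@H](O)C(C)(C)O[Si](CC)(CC)CC | intermediate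
27 | 13-O-triethylsilyl ether of 28 (3R,4R,5S,8S,11R,12R,14S,16R) | C=C1C[C@H]2O[C@H]2[C@@](C)(O)CC[C@@H]2C3=C[C@H]([C@@H](O)C(C)(C)O[Si](CC)(CC)CC)O[C@@H]3OC[C@@H]12 | intermediate
28 | CNP0281409.2 (3R,4R,5S,8S,11R,12R,14S,16R) | C=C1C[C@H]2O[C@H]2[C@@](C)(O)CC[C@@H]2C3=C[C@H]([C@@H](O)C(C)(C)O)O[C@@H]3OC[C@@H]12 | target

Total step count: 20. Longest linear sequence: 14 steps (from 7 through steps 4–12 and 16–20; the sequence from 1 is equally long).

Steps most likely to fail

1. Step 8 (ring-closing metathesis). Ruthenium may still load on the carbinol vinyl group and close onto the 1,1-disubstituted alkene to a seven-membered ring, or the slow nine-membered closure may lose to oligomerisation. Fallback: setting out from 12, the 1,1-disubstituted alkene is taken out of play by selective epoxidation with mCPBA (1.0 equiv, NaHCO3, CH2Cl2, −20 °C) to the C1 spiro-epoxide of 12 F1. Metathesis of F1 under the conditions of step 8 can then only join the two vinyl termini and should give the nine-membered epoxy lactone silyl ether F2. Deoxygenation of F2 with PPh3 and catalytic MeReO3 (benzene, rt) restores the exocyclic methylene, and the methanolysis of step 8 brings the material back to the route at 14.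

2. Step 19 (key step). The free C12 hydroxyl may add to C9 in a competing 5-endo closure to a spiro dihydrofuran, or the lactol may react through its open hydroxy allenal so that the furanium intermediate loses H-11 and aromatises. Fallback: setting out from 25, the C12 hydroxyl is silylated (Et3SiCl, imidazole, DMF, 0 °C) to the 12-O-triethylsilyl allenyl lactone F3. Reduction with i-Bu2AlH (CH2Cl2, −78 °C) gives the corresponding lactol F4, in which the lactol hydroxyl is the only nucleophile within reach of the allene. Cyclisation with AgNO3 (20 mol %, acetone, rt) should give the 12,13-bis-O-triethylsilyl ether of the target F5, and Bu4NF removes both silyl groups so that the sequence comes back to the route at 28.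

3. Step 17 (carbonylative lactonisation). The allenylpalladium intermediate may equilibrate before CO insertion and intramolecular capture, which erodes the centre-to-axis transfer, or the tethered hydroxyl may add to the central carbon of the allenyl/propargyl palladium species; excess phosphine may also racemise the allenoate. Fallback: setting out from 24, the carbonylation is run in methanol (Pd2(dba)3·CHCl3, PPh3, CO 20 bar, MeOH, rt), where the solvent captures the acylpalladium quickly, to give the methyl allenoate diol F6. Neutral transesterification with the distannoxane (ClBu2Sn)2O (5 mol %, toluene, 60 °C) then closes the six-membered lactone and comes back to the route at 25.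

Further compounds
F1 | step 8 | C1 spiro-epoxide of 12 (oxirane on the former 1,1-disubstituted alkene; both epimers) | O=C1OC[C@@H](C2(CC=C)CO2)[C@@H]1CC[C@](C)(O[Si](C)(C)C)C=C
F2 | step 8 | nine-membered epoxy lactone silyl ether (13 with a spiro-oxirane in place of the exocyclic methylene) | C1OC12C/C=C\[C@@](C)(O[Si](C)(C)C)CC[C@@H]3C(=O)OC[C@@H]23
F3 | step 19 | 12-O-triethylsilyl ether of 25 | O=C3OC[C@H]1C(=C)C[C@H]2O[C@H]2[C@@](C)(O)CC[C@@H]1C3=[C@]=C([H])[C@@H](O[Si](CC)(CC)CC)C(C)(C)O[Si](CC)(CC)CC
F4 | step 19 | lactol of F3 (C14 hemiacetal; both anomers) | OC3OC[C@H]1C(=C)C[C@H]2O[C@H]2[C@@](C)(O)CC[C@@H]1C3=[C@]=C([H])[C@@H](O[Si](CC)(CC)CC)C(C)(C)O[Si](CC)(CC)CC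
F5 | step 19 | 12,13-bis-O-triethylsilyl ether of 28 | C=C1C[C@H]2O[C@H]2[C@@](C)(O)CC[C@@H]2C3=C[C@H]([C@@H](O[Si](CC)(CC)CC)C(C)(C)O[Si](CC)(CC)CC)O[C@@H]3OC[C@@H]12
F6 | step 17 | methyl (Sa)-allenoate diol (open-chain methyl ester of 25 with free C15 hydroxyl) | C=C1C[C@H]2O[C@H]2[C@@](C)(O)CC[C@H](C(C(=O)OC)=[C@]=C([H])[C@@H](O)C(C)(C)O[Si](CC)(CC)CC)[C@H]1CO
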